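**Plan**
- Retrosynthesis: cut C2–C1′ (ring B off a chromone), then O1–C2 and C4–C4a (ring C back to a free C8a phenol), then C8–C8a and C6–C7 of ring A (ynol silyl ether + 3-ethoxycyclobutenone), and last the ynol carbon and the C2″–CH2 bond of the side chain.
- Forward: the side chain is made first (steps 1–8), ring A is grown around its alkyne terminus (step 9), ring C is closed as a chromone on the only free phenol (steps 10–12), ring B is joined last (step 15), then deprotection (steps 16–17).
- Enabling feature: ring A is a benzene with oxygen on C5, C7 and C8a and the side chain on C8 between C7–O and C8a–O1. C8/C7 map onto the two carbons of a siloxyalkyne and C8a/C4a/C5/C6 onto a 3-alkoxy vinylketene, so the ring arrives with its oxygens already differentiated (C8a–OH free, C7–OTIPS, C5–OEt).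
- Stereochemistry: C3″ comes from methyl (R)-3-hydroxy-2-methylpropanoate, C2″ from conjugate allylation anti to that methyl group in a six-membered lactone, and C2 from a chiral rhodium catalyst.

Key step: step 9

Abbreviations: TBS = tert-butyldimethylsilyl, TIPS = triisopropylsilyl, MOM = methoxymethyl. R(OTBS) = (2R,3S)-4-[(TBS)oxy]-3-methyl-2-(3-methylbut-2-en-1-yl)butyl; R(OH) = the same chain with a free 4-hydroxyl.

Assumption: the sense of induction of the rhodium/chiral diene catalyst in step 15 is assigned by analogy with simple chromones; the ligand antipode that delivers the aryl group to the Re face of C2 (giving 2S) is to be confirmed on a model chromone and is the one used.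

**Step 1**
Reactants: 1 methyl (R)-3-hydroxy-2-methylpropanoate
Product: 2 methyl (2R)-3-[(TBS)oxy]-2-methylpropanoate
Conditions: TBSCl, imidazole, CH2Cl2, 0 °C → rt
Reagents that add atoms: tert-butyldimethylsilyl chloride, CC(C)(C)[Si](C)(C)Cl
Why: Standard silylation of a primary alcohol masks the hydroxyl for the reduction and olefination; the stereocentre (later C3″) is not touched.

**Step 2**
Reactants: 2 methyl (2R)-3-[(TBS)oxy]-2-methylpropanoate
Product: 3 (2R)-3-[(TBS)oxy]-2-methylpropanal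
Conditions: DIBAL-H (1.05 equiv), CH2Cl2, −78 °C; Rochelle salt; used crude at once
Reagents that add atoms: none
Why: Partial DIBAL-H reduction of the ester stops at the aluminium hemiacetal at −78 °C, and immediate use of the α-methyl aldehyde should avoid epimerisation.

**Step 3**
Reactants: 3 (2R)-3-[(TBS)oxy]-2-methylpropanal
Product: 4 methyl (2Z,4S)-5-[(TBS)oxy]-4-methylpent-2-enoate
Conditions: (CF3CH2O)2P(O)CH2CO2Me, KHMDS, 18-crown-6, THF, −78 °C
Reagents that add atoms: methyl bis(2,2,2-trifluoroethyl)phosphonoacetate, COC(=O)CP(=O)(OCC(F)(F)F)OCC(F)(F)F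
Why: The Still–Gennari olefination should give the (Z)-enoate under kinetic control at a temperature where the α-stereocentre of the aldehyde is configurationally safe.

**Step 4**
Reactants: 4 methyl (2Z,4S)-5-[(TBS)oxy]-4-methylpent-2-enoate
Product: 6 (5S)-5-methyl-5,6-dihydro-2H-pyran-2-one, via hydroxy enoate 5 (not isolated)
Conditions: TsOH·H2O (cat.), MeOH, rt; then toluene, 50 °C
Reagents that add atoms: none
Why: Acid-catalysed desilylation frees the hydroxyl, which lactonises onto the cis-disposed ester (intramolecular transesterification) to the unsaturated δ-lactone.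

**Step 5**
Reactants: 6 (5S)-5-methyl-5,6-dihydro-2H-pyran-2-one; 7 allylmagnesium bromide
Product: 9 (4R,5S)-5-methyl-4-(prop-2-en-1-yl)oxan-2-one, via silyl ketene acetal 8 (not isolated)
Conditions: 7, CuBr·SMe2 (1.5 equiv each), TMSCl, THF, −78 °C; aq. NH4Cl
Reagents that add atoms: none
Why: TMSCl-accelerated conjugate addition of an allylcopper reagent should deliver the allyl group to C4 of the half-chair lactone on the face opposite the adjacent C5 methyl group, setting the trans relationship (C2″ of the target).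

**Step 6**
Reactants: 9 (4R,5S)-5-methyl-4-(prop-2-en-1-yl)oxan-2-one
Product: 10 (4R,5S)-5-methyl-4-(3-methylbut-2-en-1-yl)oxan-2-one
Conditions: 2-methylbut-2-ene (excess), Grubbs second-generation catalyst (3 mol%), CH2Cl2, 40 °C
Reagents that add atoms: 2-methylbut-2-ene, CC=C(C)C
Why: Olefin cross-metathesis with 2-methylbut-2-ene converts the terminal allyl group into the prenyl group with loss of propene and leaves the lactone and both stereocentres alone.

**Step 7**
Reactants: 10 (4R,5S)-5-methyl-4-(3-methylbut-2-en-1-yl)oxan-2-one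
Product: 12 methyl (3R,4S)-5-[(TBS)oxy]-4-methyl-3-(3-methylbut-2-en-1-yl)pentanoate, via hydroxy ester 11 (not isolated)
Conditions: K2CO3 (cat.), MeOH, 0 °C; AcOH, concentrate cold; then TBSCl, imidazole, DMF, 0 °C → rt
Reagents that add atoms: methanol, CO; tert-butyldimethylsilyl chloride, CC(C)(C)[Si](C)(C)Cl
Why: Base-catalysed methanolysis (transesterification) opens the δ-lactone and immediate silylation traps the open hydroxy ester before it can relactonise.

**Step 8**
Reactants: 12 methyl (3R,4S)-5-[(TBS)oxy]-4-methyl-3-(3-methylbut-2-en-1-yl)pentanoate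
Product: 15 tert-butyldimethyl{[(2S,3R)-2-methyl-3-(3-methylbut-2-en-1-yl)-6-[(TIPS)oxy]hex-5-yn-1-yl]oxy}silane, via dibromo enolate 13 (not isolated), via lithium ynolate 14 (not isolated)
Conditions: CH2Br2, LiTMP, THF, −78 °C; n-BuLi, −78 → 0 °C; TIPSCl, −78 °C → rt
Reagents that add atoms: dibromomethane, BrCBr; triisopropylsilyl chloride, CC(C)[Si](Cl)(C(C)C)C(C)C
Why: In the Kowalski ester homologation, dibromomethyllithium acylation, bromine–lithium exchange and 1,2-alkyl shift give the ynolate, which the bulky silyl chloride should trap on oxygen to the isolable ynol silyl ether.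

**Step 9**
Reactants: 15 tert-butyldimethyl{[(2S,3R)-2-methyl-3-(3-methylbut-2-en-1-yl)-6-[(TIPS)oxy]hex-5-yn-1-yl]oxy}silane; 16 3-ethoxycyclobut-2-en-1-one
Product: 21 2-[R(OTBS)]-5-ethoxy-3-[(TIPS)oxy]phenol, via vinylketene 17 (not isolated), via vinylcyclobutenone 18 (not isolated), via dienylketene 19 (not isolated), via cyclohexadienone 20 (not isolated)
Conditions: 16 (1.2 equiv, added in portions), toluene (0.3 M), 80 °C then 110 °C, argon
Reagents that add atoms: none
Why: Heating opens 16 by 4π electrocyclic cleavage of its C1–C4 bond to the 3-ethoxyvinylketene 17, whose ketene carbon is attacked by the nucleophilic, alkyl-bearing carbon of ynol ether 15 in a regiospecific [2+2] cycloaddition (new bonds C8–C8a and C6–C7) to give 18; a second 4π opening gives dienylketene 19, and ring A then closes by thermal disrotatory 6π electrocyclisation (C8a–C4a) to 20, which tautomerises to phenol 21. This is the Danheiser benzannulation in its siloxyalkyne variant, a known route from cyclobutenones to resorcinol monosilyl ethers, run here with a 3-alkoxy partner so that the third oxygen (C5–OEt) is carried in. No stereocentre is formed, and the two side-chain centres lie three and four atoms from the reacting alkyne and should pass through unchanged. The selectivity needed is regiochemical (side chain ortho to the new hydroxyl, siloxy group meta to it) and is fixed by the polarisation of the ynol ether, whose β-carbon bonds to the electrophilic ketene carbon. The ketene oxygen ends as the only free hydroxyl (C8a–OH) next to the side chain, while C7–O is silylated and C5–O is an ether, so the 6- versus 8-alkyl ambiguity of phloroglucinol chemistry does not arise. The trisubstituted alkene and both silyl ethers are inert to the neutral thermal conditions, and portionwise addition of 16 limits ketene dimerisation and acylation of the product phenol.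

**Step 10**
Reactants: 21 2-[R(OTBS)]-5-ethoxy-3-[(TIPS)oxy]phenol
Product: 22 1-[R(OTBS)]-4-ethoxy-2-(methoxymethoxy)-6-[(TIPS)oxy]benzene
Conditions: MOMCl, iPr2NEt, CH2Cl2, 0 °C → rt
Reagents that add atoms: chloromethyl methyl ether, COCCl
Why: O-Alkylation of the single free phenol (Williamson-type) installs an acetal that serves as the directing group for the next metalation.

**Step 11**
Reactants: 22 1-[R(OTBS)]-4-ethoxy-2-(methoxymethoxy)-6-[(TIPS)oxy]benzene
Product: 24 1-{3-[R(OTBS)]-6-ethoxy-2-(methoxymethoxy)-4-[(TIPS)oxy]phenyl}ethan-1-one, via aryllithium 23 (not isolated)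
Conditions: n-BuLi, TMEDA, THF, 0 °C; then MeC(O)N(OMe)Me, −78 °C → rt
Reagents that add atoms: N-methoxy-N-methylacetamide, CC(=O)N(C)OC
Why: Directed ortho-metalation should occur at the ring CH flanked by the chelating OMOM and OEt groups (C4a) and not at the CH next to the bulky, weakly directing OTIPS group (C6), and Weinreb acylation of the aryllithium stops at the methyl ketone.

**Step 12**
Reactants: 24 1-{3-[R(OTBS)]-6-ethoxy-2-(methoxymethoxy)-4-[(TIPS)oxy]phenyl}ethan-1-one
Product: 26 5-ethoxy-8-[R(OH)]-7-[(TIPS)oxy]-4H-chromen-4-one, via enaminone 25 (not isolated)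
Conditions: DMF–DMA, toluene, 100 °C; concentrate; HCl (1.25 M in MeOH), rt
Reagents that add atoms: N,N-dimethylformamide dimethyl acetal, COC(OC)N(C)C
Why: In this enaminone route to chromones, acid cleaves the ortho-carbonyl MOM acetal and the liberated C8a–OH adds to the β-carbon with loss of dimethylamine; the primary TBS ether is methanolysed on purpose, and the aryl TIPS and ethyl ethers, which are slower under Brønsted acid, should stay.

**Step 13**
Reactants: 27 4-bromobenzene-1,3-diol
Product: 28 1-bromo-2,4-bis(methoxymethoxy)benzene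
Conditions: MOMCl, iPr2NEt, CH2Cl2, 0 °C → rt
Reagents that add atoms: chloromethyl methyl ether, COCCl
Why: Double O-alkylation gives base-stable, sterically small acetal protection suited to an ortho-substituted boronic acid.

**Step 14**
Reactants: 28 1-bromo-2,4-bis(methoxymethoxy)benzene
Product: 31 [2,4-bis(methoxymethoxy)phenyl]boronic acid, via aryllithium 29 (not isolated), via boronate ester 30 (not isolated)
Conditions: n-BuLi, THF, −78 °C; B(OiPr)3, −78 °C → rt; aq. NH4Cl
Reagents that add atoms: triisopropyl borate, CC(C)OB(OC(C)C)OC(C)C; water, O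
Why: Bromine–lithium exchange, borylation of the chelated aryllithium and mild hydrolysis of the boronate ester are standard for electron-rich arylboronic acids.

**Step 15**
Reactants: 26 5-ethoxy-8-[R(OH)]-7-[(TIPS)oxy]-4H-chromen-4-one; 31 [2,4-bis(methoxymethoxy)phenyl]boronic acid
Product: 32 (2S)-2-[2,4-bis(methoxymethoxy)phenyl]-5-ethoxy-8-[R(OH)]-7-[(TIPS)oxy]-2,3-dihydro-4H-chromen-4-one
Conditions: 31 (3 equiv), [RhCl(C2H4)2]2 (2.5 mol%), chiral diene Ph-bod* (5.5 mol%, antipode per the assumption), KOH (10 mol%), toluene/H2O 10:1, 40 °C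
Reagents that add atoms: none
Why: In the rhodium-catalysed asymmetric 1,4-addition of arylboronic acids (Hayashi–Miyaura reaction), known for chromones, the arylrhodium species inserts the C2=C3 bond and the enolate is protonated; the chiral ligand alone decides the face at C2 (Re face, 2S) because the side-chain centres are remote.

**Step 16**
Reactants: 32 (2S)-2-[2,4-bis(methoxymethoxy)phenyl]-5-ethoxy-8-[R(OH)]-7-[(TIPS)oxy]-2,3-dihydro-4H-chromen-4-one
Product: 33 (2S)-2-(2,4-dihydroxyphenyl)-5-hydroxy-8-[R(OH)]-7-[(TIPS)oxy]-2,3-dihydro-4H-chromen-4-one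
Conditions: BCl3 (1 M in CH2Cl2, 6 equiv), CH2Cl2, −78 → −20 °C; aq. NaHCO3
Reagents that add atoms: none
Why: In this Lewis acid ether cleavage, chelation of boron between C4=O and the peri C5–OEt directs dealkylation to that ether and the two MOM acetals are cleaved as well; the hindered aryl TIPS ether and the alkene should tolerate the low temperature.

**Step 17**
Reactants: 33 (2S)-2-(2,4-dihydroxyphenyl)-5-hydroxy-8-[R(OH)]-7-[(TIPS)oxy]-2,3-dihydro-4H-chromen-4-one
Product: 34 (2S)-2-(2,4-dihydroxyphenyl)-5,7-dihydroxy-8-[(2R,3S)-4-hydroxy-3-methyl-2-(3-methylbut-2-en-1-yl)butyl]-2,3-dihydro-4H-chromen-4-one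
Conditions: KHF2, MeOH, rt
Reagents that add atoms: none
Why: Bifluoride desilylation of the phenolic silyl ether runs under weakly acidic conditions, so the base-induced ring opening that would epimerise C2 of a polyhydroxyflavanone is avoided.

**Compound list**
1 | methyl (R)-3-hydroxy-2-methylpropanoate | COC(=O)[C@H](C)CO | starting material
2 | methyl (2R)-3-[(TBS)oxy]-2-methylpropanoate | COC(=O)[C@H](C)CO[Si](C)(C)C(C)(C)C | intermediate
3 | (2R)-3-[(TBS)oxy]-2-methylpropanal | O=C[C@H](C)CO[Si](C)(C)C(C)(C)C | intermediate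
4 | methyl (2Z,4S)-5-[(TBS)oxy]-4-methylpent-2-enoate | COC(=O)/C=C\[C@H](C)CO[Si](C)(C)C(C)(C)C | intermediate
5 | methyl (2Z,4S)-5-hydroxy-4-methylpent-2-enoate (hydroxy enoate) | COC(=O)/C=C\[C@H](C)CO | intermediate
6 | (5S)-5-methyl-5,6-dihydro-2H-pyran-2-one | C[C@@H]1COC(=O)C=C1 | intermediate
7 | allylmagnesium bromide | C=CC[Mg]Br | starting material
8 | trimethylsilyl ketene acetal of 9: trans-3-methyl-4-allyl-6-(trimethylsilyloxy)-3,4-dihydro-2H-pyran | C=CC[C@@H]1C=C(O[Si](C)(C)C)OC[C@H]1C | intermediate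
9 | (4R,5S)-5-methyl-4-(prop-2-en-1-yl)oxan-2-one | C=CC[C@@H]1CC(=O)OC[C@H]1C | intermediate
10 | (4R,5S)-5-methyl-4-(3-methylbut-2-en-1-yl)oxan-2-one | CC(C)=CC[C@@H]1CC(=O)OC[C@H]1C | intermediate
11 | methyl (3R,4S)-5-hydroxy-4-methyl-3-(3-methylbut-2-en-1-yl)pentanoate (hydroxy ester) | CC(C)=CC[C@H](CC(=O)OC)[C@H](C)CO | intermediate
12 | methyl (3R,4S)-5-[(TBS)oxy]-4-methyl-3-(3-methylbut-2-en-1-yl)pentanoate | CC(C)=CC[C@H](CC(=O)OC)[C@H](C)CO[Si](C)(C)C(C)(C)C | intermediate
13 | lithium (4R,5S)-1,1-dibromo-6-[(TBS)oxy]-5-methyl-4-(3-methylbut-2-en-1-yl)hex-1-en-2-olate (dibromo enolate) | CC(C)=CC[C@H](CC(O[Li])=C(Br)Br)[C@H](C)CO[Si](C)(C)C(C)(C)C | intermediate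
14 | lithium (4R,5S)-6-[(TBS)oxy]-5-methyl-4-(3-methylbut-2-en-1-yl)hex-1-yn-1-olate (lithium ynolate) | CC(C)=CC[C@H](CC#CO[Li])[C@H](C)CO[Si](C)(C)C(C)(C)C | intermediate
15 | tert-butyldimethyl{[(2S,3R)-2-methyl-3-(3-methylbut-2-en-1-yl)-6-[(TIPS)oxy]hex-5-yn-1-yl]oxy}silane | CC(C)=CC[C@H](CC#CO[Si](C(C)C)(C(C)C)C(C)C)[C@H](C)CO[Si](C)(C)C(C)(C)C | intermediate
16 | 3-ethoxycyclobut-2-en-1-one | CCOC1=CC(=O)C1 | starting material
17 | 3-ethoxybuta-1,3-dien-1-one (vinylketene) | CCOC(=C)C=C=O | intermediate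
18 | 2-[R(OTBS)]-4-(1-ethoxyethenyl)-3-[(TIPS)oxy]cyclobut-2-en-1-one (vinylcyclobutenone, both C4 epimers) | CC(C)=CC[C@H](CC1=C(O[Si](C(C)C)(C(C)C)C(C)C)C(C(=C)OCC)C1=O)[C@H](C)CO[Si](C)(C)C(C)(C)C | intermediate
19 | 2-[R(OTBS)]-5-ethoxy-3-[(TIPS)oxy]hexa-1,3,5-trien-1-one, ketene carbon and ethoxyvinyl group cis (dienylketene) | CC(C)=CC[C@H](CC(=C=O)/C(O[Si](C(C)C)(C(C)C)C(C)C)=C\C(=C)OCC)[C@H](C)CO[Si](C)(C)C(C)(C)C | intermediate
20 | 2-[R(OTBS)]-5-ethoxy-3-[(TIPS)oxy]cyclohexa-2,4-dien-1-one | CC(C)=CC[C@H](CC1=C(O[Si](C(C)C)(C(C)C)C(C)C)C=C(OCC)CC1=O)[C@H](C)CO[Si](C)(C)C(C)(C)C | intermediate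
21 | 2-[R(OTBS)]-5-ethoxy-3-[(TIPS)oxy]phenol | CC(C)=CC[C@H](Cc1c(O)cc(OCC)cc1O[Si](C(C)C)(C(C)C)C(C)C)[C@H](C)CO[Si](C)(C)C(C)(C)C | intermediate
22 | 1-[R(OTBS)]-4-ethoxy-2-(methoxymethoxy)-6-[(TIPS)oxy]benzene | CC(C)=CC[C@H](Cc1c(OCOC)cc(OCC)cc1O[Si](C(C)C)(C(C)C)C(C)C)[C@H](C)CO[Si](C)(C)C(C)(C)C | intermediate
23 | {3-[R(OTBS)]-6-ethoxy-2-(methoxymethoxy)-4-[(TIPS)oxy]phenyl}lithium | CC(C)=CC[C@H](Cc1c(OCOC)c([Li])c(OCC)cc1O[Si](C(C)C)(C(C)C)C(C)C)[C@H](C)CO[Si](C)(C)C(C)(C)C | intermediate
24 | 1-{3-[R(OTBS)]-6-ethoxy-2-(methoxymethoxy)-4-[(TIPS)oxy]phenyl}ethan-1-one | CC(C)=CC[C@H](Cc1c(OCOC)c(C(C)=O)c(OCC)cc1O[Si](C(C)C)(C(C)C)C(C)C)[C@H](C)CO[Si](C)(C)C(C)(C)C | intermediate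
25 | (E)-3-(dimethylamino)-1-{3-[R(OTBS)]-6-ethoxy-2-(methoxymethoxy)-4-[(TIPS)oxy]phenyl}prop-2-en-1-one (enaminone) | CC(C)=CC[C@H](Cc1c(OCOC)c(C(=O)/C=C/N(C)C)c(OCC)cc1O[Si](C(C)C)(C(C)C)C(C)C)[C@H](C)CO[Si](C)(C)C(C)(C)C | intermediate
26 | 5-ethoxy-8-[R(OH)]-7-[(TIPS)oxy]-4H-chromen-4-one | CC(C)=CC[C@H](Cc1c(O[Si](C(C)C)(C(C)C)C(C)C)cc(OCC)c2c1OC=CC2=O)[C@H](C)CO | intermediate
27 | 4-bromobenzene-1,3-diol (4-bromoresorcinol) | Oc1ccc(Br)c(O)c1 | starting material
28 | 1-bromo-2,4-bis(methoxymethoxy)benzene | COCOc1ccc(Br)c(OCOC)c1 | intermediate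
29 | [2,4-bis(methoxymethoxy)phenyl]lithium | [Li]c1ccc(OCOC)cc1OCOC | intermediate
30 | dipropan-2-yl [2,4-bis(methoxymethoxy)phenyl]boronate | CC(C)OB(OC(C)C)c1ccc(OCOC)cc1OCOC | intermediate
31 | [2,4-bis(methoxymethoxy)phenyl]boronic acid | OB(O)c1ccc(OCOC)cc1OCOC | intermediate
32 | (2S)-2-[2,4-bis(methoxymethoxy)phenyl]-5-ethoxy-8-[R(OH)]-7-[(TIPS)oxy]-2,3-dihydro-4H-chromen-4-one | CC(C)=CC[C@H](Cc1c(O[Si](C(C)C)(C(C)C)C(C)C)cc(OCC)c2c1O[C@H](c1ccc(OCOC)cc1OCOC)CC2=O)[C@H](C)CO | intermediate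
33 | (2S)-2-(2,4-dihydroxyphenyl)-5-hydroxy-8-[R(OH)]-7-[(TIPS)oxy]-2,3-dihydro-4H-chromen-4-one | CC(C)=CC[C@H](Cc1c(O[Si](C(C)C)(C(C)C)C(C)C)cc(O)c2c1O[C@H](c1ccc(O)cc1O)CC2=O)[C@H](C)CO | intermediate
34 | (2S)-2-(2,4-dihydroxyphenyl)-5,7-dihydroxy-8-[(2R,3S)-4-hydroxy-3-methyl-2-(3-methylbut-2-en-1-yl)butyl]-2,3-dihydro-4H-chromen-4-one | CC(C)=CC[C@H](Cc1c(O)cc(O)c2c1O[C@H](c1ccc(O)cc1O)CC2=O)[C@H](C)CO | target

**Step count**
Total: 17 steps. Longest linear sequence: 15 steps (steps 1–12, then 15–17); the boronic acid branch (steps 13–14) joins at step 15.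

**Steps most likely to fail**

1. Step 9. The 3-alkoxycyclobutenone may open only at temperatures where the electron-rich vinylketene dimerises, or acylates the phenol already formed, faster than the ynol ether captures it. The fallback makes the same vinylketene without heat and sets out from 15. Ethyl (E)-3-ethoxybut-2-enoate F1 is saponified (LiOH, THF/H2O) to (E)-3-ethoxybut-2-enoic acid F2, which oxalyl chloride and catalytic DMF convert into (E)-3-ethoxybut-2-enoyl chloride F3. Slow addition of F3 to 15 and Et3N in CH2Cl2 at room temperature should give 17 by 1,4-dehydrochlorination (as known for β,β-disubstituted acryloyl chlorides) and, by ketene–ynol ether [2+2] cycloaddition, cyclobutenone 18. Heating 18 in toluene (80–110 °C) carries it through 19 and 20, and the route is rejoined at 21.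

2. Step 15. The ortho-substituted, electron-rich boronic acid may protodeboronate faster than it transmetalates, the electron-rich chromone may insert slowly, or the facial selectivity may be poor. The fallback sets out from 24 and builds ring C by condensation instead of arylation. Methanolic HCl removes the MOM and TBS groups to give 1-{6-ethoxy-2-hydroxy-3-[R(OH)]-4-[(TIPS)oxy]phenyl}ethan-1-one F4. Aryllithium 29 is quenched with DMF to give 2,4-bis(methoxymethoxy)benzaldehyde F5. Pyrrolidine in MeOH at 50 °C (Claisen–Schmidt/Kabbe condensation) joins F4 and F5 to the 2′-hydroxychalcone F6, which closes by oxa-Michael addition to 32 and its (2R)-epimer F7. Because the side chain is enantiopure the two are diastereomers and are separated by preparative HPLC; F7 is returned to the pyrrolidine equilibration. The route is rejoined at 32.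

3. Step 16. Lewis acid activation of the C4 carbonyl may ionise the C2–O1 bond of the flavanone, which carries an electron-rich ring B, and erode the C2 configuration through the open chalcone; HCl may also add to the trisubstituted alkene. The fallback moves the dealkylation to a stage without the C2 stereocentre and sets out from 26. BCl3 (CH2Cl2, −78 → 0 °C) cleaves the chelated ethyl ether of the chromone to 5-hydroxy-8-[R(OH)]-7-[(TIPS)oxy]-4H-chromen-4-one F8. The rhodium-catalysed arylation with 31, run as in step 15, gives (2S)-2-[2,4-bis(methoxymethoxy)phenyl]-5-hydroxy-8-[R(OH)]-7-[(TIPS)oxy]-2,3-dihydro-4H-chromen-4-one F9. Dilute methanolic HCl at room temperature then removes the two MOM groups, and the route is rejoined at 33.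

**Further compounds**
F1 | step 9 | ethyl (E)-3-ethoxybut-2-enoate | CCOC(=O)/C=C(\C)OCC
F2 | step 9 | (E)-3-ethoxybut-2-enoic acid | OC(=O)/C=C(\C)OCC
F3 | step 9 | (E)-3-ethoxybut-2-enoyl chloride | ClC(=O)/C=C(\C)OCC
F4 | step 15 | 1-{6-ethoxy-2-hydroxy-3-[R(OH)]-4-[(TIPS)oxy]phenyl}ethan-1-one | CC(C)=CC[C@H](Cc1c(O)c(C(C)=O)c(OCC)cc1O[Si](C(C)C)(C(C)C)C(C)C)[C@H](C)CO
F5 | step 15 | 2,4-bis(methoxymethoxy)benzaldehyde | COCOc1ccc(C=O)c(OCOC)c1
F6 | step 15 | (E)-3-[2,4-bis(methoxymethoxy)phenyl]-1-{6-ethoxy-2-hydroxy-3-[R(OH)]-4-[(TIPS)oxy]phenyl}prop-2-en-1-one | CC(C)=CC[C@H](Cc1c(O)c(C(=O)/C=C/c2ccc(OCOC)cc2OCOC)c(OCC)cc1O[Si](C(C)C)(C(C)C)C(C)C)[C@H](C)CO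
F7 | step 15 | (2R)-epimer of 32 | CC(C)=CC[C@H](Cc1c(O[Si](C(C)C)(C(C)C)C(C)C)cc(OCC)c2c1O[C@@H](c1ccc(OCOC)cc1OCOC)CC2=O)[C@H](C)CO
F8 | step 16 | 5-hydroxy-8-[R(OH)]-7-[(TIPS)oxy]-4H-chromen-4-one | CC(C)=CC[C@H](Cc1c(O[Si](C(C)C)(C(C)C)C(C)C)cc(O)c2c1OC=CC2=O)[C@H](C)CO
F9 | step 16 | (2S)-2-[2,4-bis(methoxymethoxy)phenyl]-5-hydroxy-8-[R(OH)]-7-[(TIPS)oxy]-2,3-dihydro-4H-chromen-4-one | CC(C)=CC[C@H](Cc1c(O[Si](C(C)C)(C(C)C)C(C)C)cc(O)c2c1O[C@H](c1ccc(OCOC)cc1OCOC)CC2=O)[C@H](C)CO
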